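The readings come from a simulation for substances that don't exist; the scatter is artificial.

Early on, up to 12.0 h, the winter flask crept down to 88.8% of its starting material, and I wrote this note for whoever took over the bench.

| flask | starting material | reagent | remark | time |
|---|---|---|---|---|
| winter | 0.75 M | 1.5 equiv | the very flask that is asked about, followed so far |  |
| dawn | 1.1 M | 1.5 equiv | run made earlier |  |
| flask | 0.75 M | 1.50 equiv |  | 30 h |

| run | time / h | target / % | crystals / % | starting material / % |
|---|---|---|---|---|
| winter | 0.667 | 0.7 | 0.4 | 99.5 |
| winter | 2.00 | 1.3 | 0.5 | 98.0 |
| winter | 3.00 | 2.2 | 0.4 | 97.3 |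
| winter | 5.00 | 4.5 | 0.2 | 95.9 |
| winter | 8.00 | 6.5 | 0.8 | 92.7 |
| winter | 10.0 | 8.1 | 0.3 | 90.6 |
| winter | 12.0 | 9.7 | 0 | 88.8 |
| dawn | 1.50 | 2.2 | 0 | 97.5 |
| dawn | 3.00 | 3.5 | 0.9 | 95.7 |
| dawn | 5.00 | 7.3 | 0 | 92.5 |
| dawn | 6.00 | 8.2 | 0.2 | 91.9 |
| dawn | 8.00 | 10.4 | 0 | 88.9 |
| dawn | 10.0 | 11.4 | 0 | 86.9 |
| dawn | 12.0 | 14.7 | 0.3 | 84.9 |

(standard deviation of a reading: 0.5 percentage points)

- amounts and yields of target count crystals too
- given per volume of solution although it is solid: crystals
- the numbers in the tables scatter by 0.5 percentage points (one standard deviation)
- candidate steps: starting material + reagent -> target; starting material -> side product; crystals <-> target; reagent + target -> over-reaction product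

- the target and crystals together standing at 30 h, as a percentage of the starting material charged
- concentration of target in solution at 30 h, in percent of saturation

I followed one molecule of starting material and asked its chance of standing as target once it had left. At the last winter reading, target over fraction of charge lost came to 86.6%, and this I called the keeping share, the selectivity, though dawn's last reading, from a stronger charge, gave 97.4%, so I held the winter figure as a loose reading. Taking the same fraction from each equal stretch of time, I expected 74.3% of the starting material at 30 h, and so 22.3% target and crystals together in the winter flask. I asked that it stay closed and stirred, and that nobody worry over its crystal readings, which stayed at or below 0.8% with a scatter of 0.5 percentage points.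

The forecast gave 22.5% (from 20.5% to 24.5%) and 85% of saturation, adding “Crystallisation would barely change the total”.

The winter flask gave 20.2% and 79.7% of saturation.

    starting material + reagent → target (k = 0.00850 M⁻¹ h⁻¹)
    starting material → side product (k = 5.80 × 10⁻⁴ h⁻¹)
    crystals ⇌ target, rate k3*(cs3 - [target]) while solid is left; crystals form when [target] > cs3 (solubility = 0.190 M, k = 4.80 h⁻¹)
    reagent + target → over-reaction product (k = 0.00780 M⁻¹ h⁻¹)

With the 24.3% of the charge truly lost, the keeping share gave 21.1% for the winter flask. In the neighbour flask at 0.19 M, it gave 7.32% against a simulated 6.57%. The winter flask stood at 20.2% partly because it was read so early, the largest single effect though not the main reason: the same flask read at 300 h held 42.7%, a gain of 23 points.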